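The readings come from a simulation with made-up constants; the scatter is artificial.

A common pitfall is to carry one loss constant for target from flask to flask, as if warmth set it.

| setting | north | north-west | blue | red |
|---|---|---|---|---|
| starting material | 29 mM | 99 mM | 150 mM | 34 mM |
| second substrate | 20.4 mM | 20.4 mM | 20.4 mM | 20.4 mM |
| free enzyme | 17 µM | 17 µM | 17 µM | 17 µM |
| temperature | 12 °C | 27 °C | 17 °C | 37 °C |
| remark | run made earlier | run made earlier |  |  |
| time |  |  | 4.0 d | 4.0 d |

| run | time / d | target / % | starting material / % |
|---|---|---|---|
| north | 0.625 | 4.3 | 95.3 |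
| north | 2.00 | 13.5 | 86.8 |
| north | 4.00 | 25.0 | 74.2 |
| north | 6.00 | 34.2 | 63.6 |
| north | 8.00 | 39.5 | 54.0 |
| north | 10.0 | 42.9 | 46.5 |
| north | 15.0 | 38.7 | 35.6 |
| north-west | 0.500 | 3.8 | 96.0 |
| north-west | 0.833 | 6.0 | 93.6 |
| north-west | 1.25 | 8.7 | 91.4 |
| north-west | 1.67 | 10.3 | 88.4 |
| north-west | 2.50 | 13.6 | 85.0 |
| north-west | 4.00 | 15.0 | 81.2 |
| north-west | 6.00 | 13.2 | 79.8 |

(scatter of a reading: 0.3 percentage points)

- what is said of target includes crystals
- crystals is a solid; its amount is given per volume of the solution
- on the list of suspects stand: starting material + free enzyme <-> starting complex; ternary complex -> free enzyme + target; second substrate + starting complex <-> ternary complex; free enzyme -> unfolded enzyme; target + free enzyme <-> isomer of the product + free enzyme; crystals <-> target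

- the winner by amount of target, in percent of the starting material charged; "neither" if no more than 2 percentage points parts them (blue / red / neither)
- how much target is there at the end, in percent of the starting material charged: blue
- how much target is there at the end, in percent of the starting material charged: red

By the last north-west reading, starting material had fallen by 20.0 mM, near the 20.4 mM of second substrate charged, and it was still falling, though more slowly than between the two readings before, so I take second substrate as the limiting reagent. Hence the ceiling, c(second substrate)/c(starting material), the share of the charged starting material that second substrate can turn over: 60.0% for red and 13.6% for blue. Target is the ceiling minus a correction, so we need to reckon that correction.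

The correction shows as charge missing from the two readings. Per unit of target, it grows by 0.107 d⁻¹ between the last two north-west readings and by 0.0704 d⁻¹ between the last two north readings. The first readings of target give rates of 2.00 mM d⁻¹ at 12 °C and 7.52 mM d⁻¹ at 27 °C, a factor of 3.77, yet the loss differs by a factor of 1.52.

Two views follow. The forecast takes a loss of about 0.3 per day, “since it is warm and more enzyme is free”, and gives 6.5% for blue, 28% for red, and red as winner.

My own reckoning differs for red. North, at 29 mM, stands nearer to red's 34 mM of starting material than north-west does, so I scale the north loss by the same temperature factor, to 0.643 d⁻¹. Letting it act over the second half of the time leaves 16.6% for red. I accept the forecast's blue and its winner.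

The flask gives 7.38% for blue and 15.5% for red, so red wins.

    starting material + free enzyme ⇌ starting complex (K = 370 M⁻¹, k = 1.10 × 10⁶ M⁻¹ h⁻¹, Ea = 49.0 kJ mol⁻¹, ΔH = −49.0 kJ mol⁻¹)
    ternary complex → free enzyme + target (k = 130 h⁻¹, Ea = 83.0 kJ mol⁻¹)
    second substrate + starting complex ⇌ ternary complex (K = 26.0 M⁻¹, k = 1.00 × 10⁵ M⁻¹ h⁻¹, Ea = 47.0 kJ mol⁻¹, ΔH = −38.0 kJ mol⁻¹)
    free enzyme → unfolded enzyme (k = 0.00210 h⁻¹, Ea = 278 kJ mol⁻¹)
    target + free enzyme ⇌ isomer of the product + free enzyme, rate k5*[free enzyme]*[target] forward; the back reaction follows from the equilibrium constant (K = 2.90, k = 37000 M⁻¹ h⁻¹, Ea = 54.0 kJ mol⁻¹, ΔH = −8.00 kJ mol⁻¹)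
    crystals ⇌ target, rate k6*(cs6 - [target]) while solid is left; crystals form when [target] > cs6 (solubility = 22.0 mM, k = 27.0 h⁻¹)
    (constants at 37 °C)

Without the step from target to isomer of the product, red holds 59.0% of target instead of 15.5%, close to the ceiling. Red's ceiling minus its 43.5% of isomer gives 16.5%, against 15.5% of target. The small correction that the forecast expected for blue has its region in a neighbour of blue charged with 0.043 mM of free enzyme. There the ceiling minus 1.12% of isomer gives 12.5%, and the flask holds 11.6% of target.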